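**Retrosynthetic overview**
- The target is a 9βH ("syn") labdane; the last operations are C7 allylic hydroxylation of the 8(17)-alkene and inversion of C3 (oxidation, then bulky hydride).
- Rings A and B are made in one operation by a Cp2TiCl radical bicyclization of a fully acylated acyclic epoxy-triene: ring A closes first (C4–C5), then ring B (C10–C9), ending as the exocyclic alkene.
- The (Z)-C8=C9 alkene of that precursor encodes the axial side chain (9βH); the threo epoxy ester at C2/C3 sets the absolute configuration.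
- The precursor is joined at C5=C10 by a Z-selective Wittig reaction of an α-silyloxy ketone (from prenal, by asymmetric aldol and hydroxyl-directed epoxidation) with an ylide.
- The ylide comes from (R)-linalool (C13) by ozonolysis, (Z)-iodo-olefination and B-alkyl Suzuki coupling.

Assumption: labdane numbering is used with C20 on the β-face; the given SMILES is read as (2R,3S,5R,7R,9S,10R,13R) with an (R)-2-methylbutanoate and an angelate [(2Z)-2-methylbut-2-enoate], and compounds 1, 4, 9, 15, 18, 26 and 29 are bought.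

**Step 1**
Reactants: 1 (R)-(−)-linalool
Product: 3 (5R)-5-ethenyl-5-methyloxolan-2-ol (lactol form of (R)-4-hydroxy-4-methylhex-5-enal), via ozonide 2 (not isolated)
Conditions: O3 (1.0 equiv, Sudan Red 7B end point), CH2Cl2, −78 °C; then Me2S, −78 °C → rt
Reagents that add atoms: ozone (O=[O+][O-])
Why: Ozonolysis cleaves the electron-rich trisubstituted alkene much faster than the vinyl group, and the aldehyde closes onto the tertiary hydroxyl as the lactol, leaving C13 (R) untouched.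

**Step 2**
Reactants: 3 (5R)-5-ethenyl-5-methyloxolan-2-ol; 4 ethyltriphenylphosphonium iodide
Product: 8 (3R,6Z)-7-iodo-3-methylocta-1,6-dien-3-ol, via ylide 5 (not isolated), via iodophosphonium salt 6 (not isolated), via iodo ylide 7 (not isolated)
Conditions: 4, n-BuLi, THF, 0 °C; I2, −78 °C; NaN(SiMe3)2, −78 → −20 °C; then 3, −78 °C → rt
Reagents that add atoms: iodine (II)
Why: Wittig olefination with an α-iodo ylide (Stork–Zhao type): the lactol opens under base and the non-stabilised iodo ylide gives the (Z)-iodoalkene (iodine cis to the chain, typically about 10:1), which fixes the later C8=C9 geometry.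

**Step 3**
Reactants: 8 (3R,6Z)-7-iodo-3-methylocta-1,6-dien-3-ol; 9 allyloxytrimethylsilane
Product: 12 (4Z,8R)-4,8-dimethyldeca-4,9-diene-1,8-diol, via alkylborane 10 (not isolated), via silyl ether 11 (not isolated)
Conditions: 9, 9-BBN-H, THF, 0 °C → rt; then 8, PdCl2(dppf) (5 mol %), AsPh3, Cs2CO3, DMF/THF/H2O, rt; then K2CO3 (cat.), MeOH, rt
Reagents that add atoms: none
Why: B-alkyl Suzuki–Miyaura coupling joins the alkylborane to the vinyl iodide with retention of the Z geometry, after which the labile trimethylsilyl ether is removed by methanolysis while the tertiary alcohol is inert.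

**Step 4**
Reactants: 12 (4Z,8R)-4,8-dimethyldeca-4,9-diene-1,8-diol
Product: 14 [(4Z,8R)-8-hydroxy-4,8-dimethyldeca-4,9-dien-1-yl]triphenylphosphonium iodide, via iodide 13 (not isolated)
Conditions: I2 (1.05 equiv), PPh3 (2.5 equiv), imidazole, MeCN/toluene, 0 °C; then 80 °C, 16 h
Reagents that add atoms: triphenylphosphine (c1ccc(cc1)P(c1ccccc1)c1ccccc1); iodine (II)
Why: Appel iodination of the primary alcohol (the tertiary allylic alcohol reacts far more slowly) is followed by SN2 quaternisation of the primary iodide by the excess phosphine.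

**Step 5**
Reactants: 15 1-(tert-butyldimethylsilyloxy)propan-2-one
Product: 17 tert-butyldimethyl{[2-(trimethylsilyloxy)prop-2-en-1-yl]oxy}silane, via lithium enolate 16 (not isolated)
Conditions: LiN(iPr)2, Me3SiCl, THF, −78 °C → 0 °C
Reagents that add atoms: chlorotrimethylsilane (C[Si](C)(C)Cl)
Why: Kinetic enolisation with LiN(iPr)2 removes the unhindered methyl proton rather than the proton next to the silyloxy group, and the enolate is O-silylated in situ.

**Step 6**
Reactants: 17 tert-butyldimethyl{[2-(trimethylsilyloxy)prop-2-en-1-yl]oxy}silane; 18 3-methylbut-2-enal (prenal)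
Product: 20 (4R)-1-(tert-butyldimethylsilyloxy)-4-hydroxy-6-methylhept-5-en-2-one, via trichlorosilyl aldolate 19 (not isolated)
Conditions: SiCl4, Denmark binaphthyldiamine-derived bisphosphoramide (5 mol %, the antipode that gives Re-face attack), iPr2NEt (cat.), CH2Cl2, −78 °C; sat. aq. NaHCO3
Reagents that add atoms: none
Why: Lewis-base-catalysed Mukaiyama aldol (Denmark): the chiral phosphoramide-bound trichlorosilyl cation activates the enal for 1,2-addition on its Re face, setting the carbinol (labdane C2) as (R), with er typically ≥95:5 for conjugated aldehydes.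

**Step 7**
Reactants: 20 (4R)-1-(tert-butyldimethylsilyloxy)-4-hydroxy-6-methylhept-5-en-2-one
Product: 21 (4R)-1-(tert-butyldimethylsilyloxy)-4-[(2S)-3,3-dimethyloxiran-2-yl]-4-hydroxybutan-2-one
Conditions: mCPBA, NaHCO3, CH2Cl2, 0 °C
Reagents that add atoms: 3-chloroperoxybenzoic acid (OOC(=O)c1cccc(Cl)c1)
Why: Hydroxyl-directed Prilezhaev epoxidation: the Z-methyl group enforces the A(1,3)-minimised conformer and the hydrogen-bonded peracid attacks syn to the hydroxyl, giving the threo epoxy alcohol (about 95:5) and so setting labdane C3.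

**Step 8**
Reactants: 21 (4R)-1-(tert-butyldimethylsilyloxy)-4-[(2S)-3,3-dimethyloxiran-2-yl]-4-hydroxybutan-2-one
Product: 22 (4R)-1-(tert-butyldimethylsilyloxy)-4-[(2S)-3,3-dimethyloxiran-2-yl]-4-(triethylsilyloxy)butan-2-one
Conditions: Et3SiCl, imidazole, DMF, 0 °C
Reagents that add atoms: chlorotriethylsilane (CC[Si](Cl)(CC)CC)
Why: Silylation of the secondary alcohol blocks retro-aldol and β-elimination in the olefination that follows and touches no stereocentre.

**Step 9**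
Reactants: 14 [(4Z,8R)-8-hydroxy-4,8-dimethyldeca-4,9-dien-1-yl]triphenylphosphonium iodide; 22 (4R)-1-(tert-butyldimethylsilyloxy)-4-[(2S)-3,3-dimethyloxiran-2-yl]-4-(triethylsilyloxy)butan-2-one
Product: 24 (3R,6Z,10Z,13R)-11-[(tert-butyldimethylsilyloxy)methyl]-13-[(2S)-3,3-dimethyloxiran-2-yl]-3,7-dimethyl-13-(triethylsilyloxy)trideca-1,6,10-trien-3-ol, via oxido ylide 23 (not isolated)
Conditions: 14, NaN(SiMe3)2 (2.2 equiv), THF, −78 → 0 °C; then 22, −78 °C → rt
Reagents that add atoms: none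
Why: Wittig olefination of an α-alkoxy ketone with a non-stabilised ylide (Still's Z-selective variant) places the CH2OSi group cis to the incoming chain (typically ≥10:1), the geometry that later puts C6 equatorial on ring A.

**Step 10**
Reactants: 24 (3R,6Z,10Z,13R)-11-[(tert-butyldimethylsilyloxy)methyl]-13-[(2S)-3,3-dimethyloxiran-2-yl]-3,7-dimethyl-13-(triethylsilyloxy)trideca-1,6,10-trien-3-ol
Product: 25 (3R,6Z,10Z,13R)-13-[(2S)-3,3-dimethyloxiran-2-yl]-11-(hydroxymethyl)-3,7-dimethyltrideca-1,6,10-triene-3,13-diol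
Conditions: Bu4NF, AcOH, THF, 0 °C → rt
Reagents that add atoms: none
Why: Fluoride cleaves both silyl ethers, and the acetic acid buffer keeps the epoxy alcohol from Payne rearrangement.

**Step 11**
Reactants: 25 (3R,6Z,10Z,13R)-13-[(2S)-3,3-dimethyloxiran-2-yl]-11-(hydroxymethyl)-3,7-dimethyltrideca-1,6,10-triene-3,13-diol; 26 (R)-2-methylbutanoic acid
Product: 28 [(3R,6Z,10Z,13R)-13-[(2S)-3,3-dimethyloxiran-2-yl]-3,13-dihydroxy-3,7-dimethyltrideca-1,6,10-trien-11-yl]methyl (2R)-2-methylbutanoate, via O-acylisourea 27 (not isolated)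
Conditions: 26 (1.05 equiv), DCC, DMAP (5 mol %), CH2Cl2, −20 °C
Reagents that add atoms: none
Why: Steglich esterification at low temperature acylates the primary allylic hydroxyl much faster than the hindered secondary epoxy alcohol or the tertiary alcohol, and catalytic DMAP does not racemise the acid.

**Step 12**
Reactants: 28 [(3R,6Z,10Z,13R)-13-[(2S)-3,3-dimethyloxiran-2-yl]-3,13-dihydroxy-3,7-dimethyltrideca-1,6,10-trien-11-yl]methyl (2R)-2-methylbutanoate; 29 angelic acid [(2Z)-2-methylbut-2-enoic acid]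
Product: 31 [(3R,6Z,10Z,13R)-13-[(2S)-3,3-dimethyloxiran-2-yl]-3-hydroxy-3,7-dimethyl-13-{[(2Z)-2-methylbut-2-enoyl]oxy}trideca-1,6,10-trien-11-yl]methyl (2R)-2-methylbutanoate, via mixed anhydride 30 (not isolated)
Conditions: 29, 2,4,6-trichlorobenzoyl chloride, Et3N, toluene, rt; then 28, 70 °C
Reagents that add atoms: none
Why: Yamaguchi-type esterification through the 2,4,6-trichlorobenzoyl mixed anhydride is the established way to make angelates without Z-to-E isomerisation, and the tertiary alcohol does not react.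

**Step 13**
Reactants: 31 [(3R,6Z,10Z,13R)-13-[(2S)-3,3-dimethyloxiran-2-yl]-3-hydroxy-3,7-dimethyl-13-{[(2Z)-2-methylbut-2-enoyl]oxy}trideca-1,6,10-trien-11-yl]methyl (2R)-2-methylbutanoate
Product: 33 2α-angeloyloxy-20-[(2R)-2-methylbutanoyloxy]-9βH-labda-8(17),14-diene-3β,13-diol (2R,3R,5R,9R,10S,13R), via titanium alkoxide 32 (not isolated)
Conditions: Cp2TiCl2 (2.5 equiv), Mn dust (gives Cp2TiCl, trivalent titanium), THF, rt, slow addition of 31 (0.01 M), argon; then 0.5 M HCl, 0 °C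
Reagents that add atoms: none
Why: Titanocene-mediated radical epoxypolyene cyclisation (Nugent–RajanBabu epoxide opening, two 6-endo closures, then β-hydride loss to the exocyclic alkene): ring A closes through an all-equatorial chair (3-OTi, 2-OAng and C6 equatorial) and ring B through a chair in which the Z-alkene places C11 axial, so C5, C10 and C9 (9βH) are set from the epoxide configuration in one operation.

**Step 14**
Reactants: 33 2α-angeloyloxy-20-[(2R)-2-methylbutanoyloxy]-9βH-labda-8(17),14-diene-3β,13-diol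
Product: 34 2α-angeloyloxy-13-hydroxy-20-[(2R)-2-methylbutanoyloxy]-9βH-labda-8(17),14-dien-3-one (2R,5R,9R,10S,13R)
Conditions: Dess–Martin periodinane, NaHCO3, CH2Cl2, 0 °C → rt
Reagents that add atoms: none
Why: Dess–Martin oxidation converts the only secondary alcohol under buffered conditions, while the tertiary alcohol, alkenes and esters are inert.

**Step 15**
Reactants: 34 2α-angeloyloxy-13-hydroxy-20-[(2R)-2-methylbutanoyloxy]-9βH-labda-8(17),14-dien-3-one
Product: 35 2α-angeloyloxy-20-[(2R)-2-methylbutanoyloxy]-9βH-labda-8(17),14-diene-3α,13-diol (2R,3S,5R,9R,10S,13R)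
Conditions: LiB(sec-Bu)3H, THF, −78 °C; AcOH, −78 °C
Reagents that add atoms: none
Why: Bulky-hydride ketone reduction: LiB(sec-Bu)3H attacks the 4,4-dimethyl-3-ketone along the equatorial trajectory and gives the axial 3α-alcohol cis to the 2α-ester, and the cold acetic acid quench prevents acyl migration.

**Step 16**
Reactants: 35 2α-angeloyloxy-20-[(2R)-2-methylbutanoyloxy]-9βH-labda-8(17),14-diene-3α,13-diol
Product: 36 2α-angeloyloxy-20-[(2R)-2-methylbutanoyloxy]-9βH-labda-8(17),14-diene-3α,7α,13-triol (2R,3S,5R,7R,9S,10R,13R), the target CNP0391865.1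
Conditions: SeO2 (0.3 equiv), t-BuOOH, CH2Cl2, 0 °C → rt
Reagents that add atoms: tert-butyl hydroperoxide (CC(C)(C)OO)
Why: Riley (SeO2) allylic oxidation: the ene reaction at the exocyclic alkene removes the axial H7 and the 2,3-sigmatropic shift returns oxygen axially to C7 with the double bond restored at C8–C17, as known for labd-8(17)-enes, giving the 7α-alcohol.

**Compound list**
1 | (R)-(−)-linalool, (3R)-3,7-dimethylocta-1,6-dien-3-ol | CC(C)=CCC[C@@](C)(O)C=C | starting material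
2 | 5-[(3R)-3-hydroxy-3-methylpent-4-en-1-yl]-3,3-dimethyl-1,2,4-trioxolane (ozonide) | CC1(C)OOC(CC[C@@](C)(O)C=C)O1 | intermediate
3 | (5R)-5-ethenyl-5-methyloxolan-2-ol | C=C[C@@]1(C)CCC(O)O1 | intermediate
4 | ethyltriphenylphosphonium iodide | CC[P+](c1ccccc1)(c1ccccc1)c1ccccc1.[I-] | starting material
5 | ethylidenetriphenylphosphorane | CC=P(c1ccccc1)(c1ccccc1)c1ccccc1 | intermediate
6 | (1-iodoethyl)triphenylphosphonium iodide | CC(I)[P+](c1ccccc1)(c1ccccc1)c1ccccc1.[I-] | intermediate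
7 | (1-iodoethylidene)triphenylphosphorane | CC(I)=P(c1ccccc1)(c1ccccc1)c1ccccc1 | intermediate
8 | (3R,6Z)-7-iodo-3-methylocta-1,6-dien-3-ol | C/C(I)=C/CC[C@@](C)(O)C=C | intermediate
9 | allyloxytrimethylsilane | C=CCO[Si](C)(C)C | starting material
10 | 9-[3-(trimethylsilyloxy)propyl]-9-borabicyclo[3.3.1]nonane | C[Si](C)(C)OCCCB1C2CCCC1CCC2 | intermediate
11 | (3R,6Z)-3,7-dimethyl-10-(trimethylsilyloxy)deca-1,6-dien-3-ol | C[Si](C)(C)OCCC/C(C)=C\CC[C@@](C)(O)C=C | intermediate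
12 | (4Z,8R)-4,8-dimethyldeca-4,9-diene-1,8-diol | OCCC/C(C)=C\CC[C@@](C)(O)C=C | intermediate
13 | (3R,6Z)-10-iodo-3,7-dimethyldeca-1,6-dien-3-ol | ICCC/C(C)=C\CC[C@@](C)(O)C=C | intermediate
14 | [(4Z,8R)-8-hydroxy-4,8-dimethyldeca-4,9-dien-1-yl]triphenylphosphonium iodide | [I-].C=C[C@](C)(O)CC/C=C(/C)CCC[P+](c1ccccc1)(c1ccccc1)c1ccccc1 | intermediate
15 | 1-(tert-butyldimethylsilyloxy)propan-2-one | CC(=O)CO[Si](C)(C)C(C)(C)C | starting material
16 | lithium 3-(tert-butyldimethylsilyloxy)prop-1-en-2-olate | [Li+].C=C([O-])CO[Si](C)(C)C(C)(C)C | intermediate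
17 | tert-butyldimethyl{[2-(trimethylsilyloxy)prop-2-en-1-yl]oxy}silane | C=C(O[Si](C)(C)C)CO[Si](C)(C)C(C)(C)C | intermediate
18 | 3-methylbut-2-enal (prenal) | CC(C)=CC=O | starting material
19 | (4R)-1-(tert-butyldimethylsilyloxy)-6-methyl-4-(trichlorosilyloxy)hept-5-en-2-one | CC(C)=C[C@H](O[Si](Cl)(Cl)Cl)CC(=O)CO[Si](C)(C)C(C)(C)C | intermediate
20 | (4R)-1-(tert-butyldimethylsilyloxy)-4-hydroxy-6-methylhept-5-en-2-one | CC(C)=C[C@H](O)CC(=O)CO[Si](C)(C)C(C)(C)C | intermediate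
21 | (4R)-1-(tert-butyldimethylsilyloxy)-4-[(2S)-3,3-dimethyloxiran-2-yl]-4-hydroxybutan-2-one | CC1(C)O[C@H]1[C@H](O)CC(=O)CO[Si](C)(C)C(C)(C)C | intermediate
22 | (4R)-1-(tert-butyldimethylsilyloxy)-4-[(2S)-3,3-dimethyloxiran-2-yl]-4-(triethylsilyloxy)butan-2-one | CC1(C)O[C@H]1[C@H](O[Si](CC)(CC)CC)CC(=O)CO[Si](C)(C)C(C)(C)C | intermediate
23 | sodium (3R,6Z)-3,7-dimethyl-10-(triphenyl-λ5-phosphanylidene)deca-1,6-dien-3-olate | [Na+].C=C[C@](C)([O-])CC/C=C(/C)CCC=P(c1ccccc1)(c1ccccc1)c1ccccc1 | intermediate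
24 | (3R,6Z,10Z,13R)-11-[(tert-butyldimethylsilyloxy)methyl]-13-[(2S)-3,3-dimethyloxiran-2-yl]-3,7-dimethyl-13-(triethylsilyloxy)trideca-1,6,10-trien-3-ol | CC1(C)O[C@H]1[C@H](O[Si](CC)(CC)CC)C/C(CO[Si](C)(C)C(C)(C)C)=C/CC/C(C)=C\CC[C@@](C)(O)C=C | intermediate
25 | (3R,6Z,10Z,13R)-13-[(2S)-3,3-dimethyloxiran-2-yl]-11-(hydroxymethyl)-3,7-dimethyltrideca-1,6,10-triene-3,13-diol | CC1(C)O[C@H]1[C@H](O)C/C(CO)=C/CC/C(C)=C\CC[C@@](C)(O)C=C | intermediate
26 | (R)-2-methylbutanoic acid | CC[C@@H](C)C(=O)O | starting material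
27 | N,N'-dicyclohexyl-O-[(2R)-2-methylbutanoyl]isourea | CC[C@@H](C)C(=O)OC(=NC1CCCCC1)NC1CCCCC1 | intermediate
28 | [(3R,6Z,10Z,13R)-13-[(2S)-3,3-dimethyloxiran-2-yl]-3,13-dihydroxy-3,7-dimethyltrideca-1,6,10-trien-11-yl]methyl (2R)-2-methylbutanoate | CC1(C)O[C@H]1[C@H](O)C/C(COC(=O)[C@H](C)CC)=C/CC/C(C)=C\CC[C@@](C)(O)C=C | intermediate
29 | angelic acid, (2Z)-2-methylbut-2-enoic acid | C/C=C(/C)C(=O)O | starting material
30 | (2Z)-2-methylbut-2-enoic 2,4,6-trichlorobenzoic anhydride | C/C=C(/C)C(=O)OC(=O)c1c(Cl)cc(Cl)cc1Cl | intermediate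
31 | [(3R,6Z,10Z,13R)-13-[(2S)-3,3-dimethyloxiran-2-yl]-3-hydroxy-3,7-dimethyl-13-{[(2Z)-2-methylbut-2-enoyl]oxy}trideca-1,6,10-trien-11-yl]methyl (2R)-2-methylbutanoate | CC1(C)O[C@H]1[C@H](OC(=O)/C(C)=C\C)C/C(COC(=O)[C@H](C)CC)=C/CC/C(C)=C\CC[C@@](C)(O)C=C | intermediate
32 | chlorobis(cyclopentadienyl)titanium 3β-alkoxide of compound 33 | C=C[C@](C)(O)CC[C@@H]1C(=C)CC[C@H]2C(C)(C)[C@@H](O[Ti](Cl)(C3C=CC=C3)C3C=CC=C3)[C@H](OC(=O)/C(C)=C\C)C[C@]12COC(=O)[C@H](C)CC | intermediate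
33 | 2α-angeloyloxy-20-[(2R)-2-methylbutanoyloxy]-9βH-labda-8(17),14-diene-3β,13-diol (2R,3R,5R,9R,10S,13R) | C=C[C@](C)(O)CC[C@@H]1C(=C)CC[C@H]2C(C)(C)[C@@H](O)[C@H](OC(=O)/C(C)=C\C)C[C@]12COC(=O)[C@H](C)CC | intermediate
34 | 2α-angeloyloxy-13-hydroxy-20-[(2R)-2-methylbutanoyloxy]-9βH-labda-8(17),14-dien-3-one (2R,5R,9R,10S,13R) | C=C[C@](C)(O)CC[C@@H]1C(=C)CC[C@H]2C(C)(C)C(=O)[C@H](OC(=O)/C(C)=C\C)C[C@]12COC(=O)[C@H](C)CC | intermediate
35 | 2α-angeloyloxy-20-[(2R)-2-methylbutanoyloxy]-9βH-labda-8(17),14-diene-3α,13-diol (2R,3S,5R,9R,10S,13R) | C=C[C@](C)(O)CC[C@@H]1C(=C)CC[C@H]2C(C)(C)[C@H](O)[C@H](OC(=O)/C(C)=C\C)C[C@]12COC(=O)[C@H](C)CC | intermediate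
36 | 2α-angeloyloxy-20-[(2R)-2-methylbutanoyloxy]-9βH-labda-8(17),14-diene-3α,7α,13-triol (2R,3S,5R,7R,9S,10R,13R) | C=C[C@](C)(O)CC[C@@H]1C(=C)[C@H](O)C[C@H]2C(C)(C)[C@H](O)[C@H](OC(=O)/C(C)=C\C)C[C@]12COC(=O)[C@H](C)CC | target

**Step count and risks**
Total step count: 16. Longest linear sequence: 12 steps (steps 1–4 then 9–16; the branch 5–8 then 9–16 is equally long).

The three steps most likely to fail:

Step 13 (radical bicyclization). The two esters may interfere: acyl transfer to the titanium alkoxide, loss of the C20 acyloxy group from the C10 radical, or addition to the angelate; low bicyclization yield and alkene regioisomers are also possible. The fallback sets out from 24 and cyclizes before any ester is present. Cp2TiCl (from Cp2TiCl2 and Mn) converts 24 into 20-(tert-butyldimethylsilyloxy)-2α-(triethylsilyloxy)-9βH-labda-8(17),14-diene-3β,13-diol F1. Bu4NF then gives 9βH-labda-8(17),14-diene-2α,3β,13,20-tetrol F2. Acid 26 with DCC/DMAP acylates the primary hydroxyl to give 20-[(2R)-2-methylbutanoyloxy]-9βH-labda-8(17),14-diene-2α,3β,13-triol F3. Mixed anhydride 30 then acylates the less hindered equatorial 2α-hydroxyl, and the route is rejoined at 33.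

Step 15 (reduction next to the angelate). Acyl migration to the new cis-alkoxide, conjugate reduction of the angelate or poor facial selectivity could spoil it. The fallback sets out from 28 and postpones the angelate. Et3SiCl/imidazole gives [(3R,6Z,10Z,13R)-13-[(2S)-3,3-dimethyloxiran-2-yl]-3-hydroxy-3,7-dimethyl-13-(triethylsilyloxy)trideca-1,6,10-trien-11-yl]methyl (2R)-2-methylbutanoate F4. Cp2TiCl cyclizes it to 20-[(2R)-2-methylbutanoyloxy]-2α-(triethylsilyloxy)-9βH-labda-8(17),14-diene-3β,13-diol F5. Dess–Martin oxidation gives 13-hydroxy-20-[(2R)-2-methylbutanoyloxy]-2α-(triethylsilyloxy)-9βH-labda-8(17),14-dien-3-one F6. LiB(sec-Bu)3H reduces this, with no neighbouring ester, to 20-[(2R)-2-methylbutanoyloxy]-2α-(triethylsilyloxy)-9βH-labda-8(17),14-diene-3α,13-diol F7. Bu4NF/AcOH gives 20-[(2R)-2-methylbutanoyloxy]-9βH-labda-8(17),14-diene-2α,3α,13-triol F8. Anhydride 30 acylates the equatorial 2α-hydroxyl in preference to the hindered axial 3α-hydroxyl, and the route is rejoined at 35.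

Step 16 (C7 hydroxylation). The axial C9 side chain sits on the same face as the oxygen to be delivered, so the 7β-epimer or over-oxidation may dominate.

**Further compounds**
F1 | step 13 | 20-(tert-butyldimethylsilyloxy)-2α-(triethylsilyloxy)-9βH-labda-8(17),14-diene-3β,13-diol | C=C[C@](C)(O)CC[C@@H]1C(=C)CC[C@H]2C(C)(C)[C@@H](O)[C@H](O[Si](CC)(CC)CC)C[C@]12CO[Si](C)(C)C(C)(C)C
F2 | step 13 | 9βH-labda-8(17),14-diene-2α,3β,13,20-tetrol | C=C[C@](C)(O)CC[C@@H]1C(=C)CC[C@H]2C(C)(C)[C@@H](O)[C@H](O)C[C@]12CO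
F3 | step 13 | 20-[(2R)-2-methylbutanoyloxy]-9βH-labda-8(17),14-diene-2α,3β,13-triol | C=C[C@](C)(O)CC[C@@H]1C(=C)CC[C@H]2C(C)(C)[C@@H](O)[C@H](O)C[C@]12COC(=O)[C@H](C)CC
F4 | step 15 | [(3R,6Z,10Z,13R)-13-[(2S)-3,3-dimethyloxiran-2-yl]-3-hydroxy-3,7-dimethyl-13-(triethylsilyloxy)trideca-1,6,10-trien-11-yl]methyl (2R)-2-methylbutanoate | CC1(C)O[C@H]1[C@H](O[Si](CC)(CC)CC)C/C(COC(=O)[C@H](C)CC)=C/CC/C(C)=C\CC[C@@](C)(O)C=C
F5 | step 15 | 20-[(2R)-2-methylbutanoyloxy]-2α-(triethylsilyloxy)-9βH-labda-8(17),14-diene-3β,13-diol | C=C[C@](C)(O)CC[C@@H]1C(=C)CC[C@H]2C(C)(C)[C@@H](O)[C@H](O[Si](CC)(CC)CC)C[C@]12COC(=O)[C@H](C)CC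
F6 | step 15 | 13-hydroxy-20-[(2R)-2-methylbutanoyloxy]-2α-(triethylsilyloxy)-9βH-labda-8(17),14-dien-3-one | C=C[C@](C)(O)CC[C@@H]1C(=C)CC[C@H]2C(C)(C)C(=O)[C@H](O[Si](CC)(CC)CC)C[C@]12COC(=O)[C@H](C)CC
F7 | step 15 | 20-[(2R)-2-methylbutanoyloxy]-2α-(triethylsilyloxy)-9βH-labda-8(17),14-diene-3α,13-diol | C=C[C@](C)(O)CC[C@@H]1C(=C)CC[C@H]2C(C)(C)[C@H](O)[C@H](O[Si](CC)(CC)CC)C[C@]12COC(=O)[C@H](C)CC
F8 | step 15 | 20-[(2R)-2-methylbutanoyloxy]-9βH-labda-8(17),14-diene-2α,3α,13-triol | C=C[C@](C)(O)CC[C@@H]1C(=C)CC[C@H]2C(C)(C)[C@H](O)[C@H](O)C[C@]12COC(=O)[C@H](C)CC
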